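**Strategy.** Everything rests on reading the C5=C6 double bond of ring B, which lies γ,δ to the one-carbon substituent C20 on quaternary C9, as the product of a Claisen ring contraction. The precursor is therefore not a decalin but a 6-(cyclohexenyl) α,β-unsaturated δ-lactone (ring oxygen on C6, carbonyl carbon = C20, side chain already on C9). In one flask Me2CuLi delivers the C17 methyl to C8 anti to the C6 substituent, TMSCl traps the ring-constrained ketene acetal, and a boat [3,3] shift forms C9–C10, closes ring B, moves the alkene to C5=C6 and relays the C6 carbinol configuration to C9 and C10. The lactone comes from ring A carbinol 11 and acrylic acid 18 by esterification and ring-closing metathesis.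

Key step: step 14

Atom labels follow halimane numbering of the target: ring A = C1–C5 and C10; ring B = C5–C10; C18 = acetoxymethyl carbon on C4; C17 = methyl on C8; C20 = methyl on C9; side chain C11–C15 with methyl C16 on C13.

Remark (assumption): the face selectivity of the lithio-enamine methylation in step 2 depends on the ligand on lithium. It is assumed that the L-valinate auxiliary in toluene/HMPA delivers the (R)-keto ester 5; if the opposite sense prevails, tert-butyl D-valinate is used with no other change.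

**Step 1**
Reactants: 1 ethyl 2-oxocyclohexane-1-carboxylate; 2 tert-butyl L-valinate (free base from the commercial hydrochloride)
Product: 3 ethyl 2-{[(2S)-1-tert-butoxy-3-methyl-1-oxobutan-2-yl]amino}cyclohex-1-ene-1-carboxylate
Conditions: BF3·OEt2 (cat.), toluene, reflux, Dean–Stark
Reagents that add atoms: none
Why: Acid-catalysed condensation of a β-keto ester with a primary amine should give the hydrogen-bonded enamino ester; no new stereocenter.

**Step 2**
Reactants: 3 enamino ester
Product: 5 ethyl (1R)-1-methyl-2-oxocyclohexane-1-carboxylate, via methylated imine 4 (not isolated)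
Conditions: LDA, toluene/HMPA, −78 °C; MeI, −78 → −40 °C; then aq. AcOH/NaOAc, rt
Reagents that add atoms: iodomethane, CI
Why: Chiral lithio-enamine alkylation: the N-lithiated enamine, chelated by the valinate ester, should be methylated on one face, which sets quaternary C4, and hydrolysis of imine 4 returns the auxiliary.

**Step 3**
Reactants: 5 keto ester
Product: 6 ethyl (1R)-1-methyl-2-{[(trifluoromethyl)sulfonyl]oxy}cyclohex-2-ene-1-carboxylate
Conditions: KHMDS, THF, −78 °C; PhNTf2, −78 → 0 °C
Reagents that add atoms: N-phenylbis(trifluoromethanesulfonimide), O=S(=O)(N(c1ccccc1)S(=O)(=O)C(F)(F)F)C(F)(F)F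
Why: Enolisation is possible only toward the CH2 side (the other α-carbon is quaternary), and O-sulfonylation of the enolate gives the enol triflate.

**Step 4**
Reactants: 6 enol triflate ester
Product: 7 (6S)-6-(hydroxymethyl)-6-methylcyclohex-1-en-1-yl trifluoromethanesulfonate
Conditions: i-Bu2AlH, CH2Cl2, −78 → 0 °C; Rochelle salt work-up
Reagents that add atoms: none
Why: Hydride reduction of the ester to the neopentyl alcohol (C18) at low temperature, to which the enol triflate is inert; C4 is untouched (the descriptor changes by priority only).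

**Step 5**
Reactants: 7 triflate alcohol
Product: 8 [(1S)-1-methyl-2-{[(trifluoromethyl)sulfonyl]oxy}cyclohex-2-en-1-yl]methyl acetate
Conditions: Ac2O, pyridine, DMAP (cat.), CH2Cl2, rt
Reagents that add atoms: acetic anhydride, CC(=O)OC(C)=O
Why: DMAP-catalysed acylation installs the C18 acetate of the target, which is carried unchanged to the end.

**Step 6**
Reactants: 8 triflate acetate
Product: 9 [(1R)-2-formyl-1-methylcyclohex-2-en-1-yl]methyl acetate
Conditions: Pd(PPh3)4 (5 mol%), LiCl, CO (3 atm), Bu3SnH (slow addition), THF, 50 °C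
Reagents that add atoms: carbon monoxide, [C-]#[O+]
Why: Palladium-catalysed reductive carbonylation (formylation) of an enol triflate: oxidative addition to zerovalent palladium, CO insertion and hydride transfer from tin to the acyl complex should give the enal (C6).

**Step 7**
Reactants: 9 enal
Product: 11 [(1R)-2-[(1R)-1-hydroxybut-3-en-1-yl]-1-methylcyclohex-2-en-1-yl]methyl acetate, via borinate ester 10 (not isolated)
Conditions: (+)-Ipc2B(allyl) (reagent of the (−)-α-pinene series), Et2O, −78 °C; then NaBO3·4H2O, THF/H2O, rt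
Reagents that add atoms: (+)-B-allyldiisopinocampheylborane, C=CCB([C@H]1C[C@H]2C[C@H](C2(C)C)[C@@H]1C)[C@H]1C[C@H]2C[C@H](C2(C)C)[C@@H]1C
Why: Brown allylboration through a chair Zimmerman–Traxler transition state under reagent control; this antipode (the (−)-reagent turns benzaldehyde-type aldehydes into the (S)-carbinols) should add to the Re face and set C6 as (R), and the mild perborate work-up spares the acetate.

**Step 8**
Reactants: 12 (3R)-5-methoxy-3-methyl-5-oxopentanoic acid (methyl hydrogen (R)-3-methylglutarate)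
Product: 13 methyl (3R)-5-hydroxy-3-methylpentanoate
Conditions: BH3·SMe2, THF, 0 °C → rt; aqueous work-up; used at once
Reagents that add atoms: none
Why: Borane reduces a carboxylic acid much faster than an ester (chemoselective reduction), so the acid end becomes C11 and the ester end stays as C15; the C13 stereocenter is not touched.

**Step 9**
Reactants: 13 hydroxy ester
Product: 14 methyl (3S)-5-iodo-3-methylpentanoate
Conditions: I2, PPh3, imidazole, CH2Cl2, 0 °C → rt
Reagents that add atoms: iodine, [I][I]
Why: Appel-type iodination of the primary alcohol, run directly after step 8 to forestall lactonisation; the descriptor changes by priority only.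

**Step 10**
Reactants: 14 iodide; 15 tert-butyl 2-(diethoxyphosphoryl)acetate
Product: 17 1-tert-butyl 7-methyl (5R)-5-methyl-2-methylideneheptanedioate, via alkylated phosphonate 16 (not isolated)
Conditions: NaH, THF/DMF, 0 → 50 °C; then K2CO3, aq. HCHO, rt
Reagents that add atoms: formaldehyde, C=O
Why: C-alkylation of the phosphonoacetate anion by the primary iodide followed by Horner–Wadsworth–Emmons olefination with formaldehyde should give the 2-substituted acrylate, which brings in C9 and C20.

**Step 11**
Reactants: 17 tert-butyl acrylate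
Product: 18 (5R)-7-methoxy-5-methyl-2-methylidene-7-oxoheptanoic acid
Conditions: CF3CO2H, CH2Cl2, 0 °C → rt
Reagents that add atoms: none
Why: Acidolysis of the tert-butyl ester (loss of isobutene) leaves the methyl ester intact.

**Step 12**
Reactants: 11 homoallylic alcohol; 18 acrylic acid
Product: 19 1-[(1R)-1-{(6R)-6-[(acetyloxy)methyl]-6-methylcyclohex-1-en-1-yl}but-3-en-1-yl] 7-methyl (5R)-5-methyl-2-methylideneheptanedioate
Conditions: EDC·HCl, DMAP, CH2Cl2, 0 °C → rt
Reagents that add atoms: none
Why: Steglich-type carbodiimide esterification of the secondary allylic alcohol, with retention at C6 because the C6–O bond is not broken.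

**Step 13**
Reactants: 19 diene ester
Product: 20 [(1R)-2-[(2R)-5-[(3R)-5-methoxy-3-methyl-5-oxopentyl]-6-oxo-3,6-dihydro-2H-pyran-2-yl]-1-methylcyclohex-2-en-1-yl]methyl acetate
Conditions: second-generation Grubbs catalyst (H2IMes)(PCy3)Cl2Ru=CHPh (5 mol%), toluene, 80 °C
Reagents that add atoms: none
Why: Ring-closing metathesis between the terminal alkene and the 1,1-disubstituted acrylate should close the unsaturated δ-lactone (C8=C9) with loss of ethene; the hindered ring A alkene does not take part.

**Step 14**
Reactants: 20 unsaturated lactone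
Product: 23 (1S,2S,5R,8aR)-5-[(acetyloxy)methyl]-1-[(3R)-5-methoxy-3-methyl-5-oxopentyl]-2,5-dimethyl-1,2,3,5,6,7,8,8a-octahydronaphthalene-1-carboxylic acid, via silyl ketene acetal 21 (not isolated), via trimethylsilyl ester 22 (not isolated)
Conditions: Me2CuLi (from CuI and MeLi), TMSCl, THF, −78 → −30 °C; then Et3N, toluene, 95 °C; then MeOH, pH 5 buffer
Reagents that add atoms: lithium dimethylcuprate Me2CuLi, [Li+].C[Cu-]C
Why: Me2CuLi/TMSCl adds the C17 methyl 1,4 to the enoate on the face anti to the C6 substituent (stereoelectronic axial attack on the half-chair, giving the 4,6-trans pattern and thus C8), and the enolate is trapped as cyclic silyl ketene acetal 21, whose ring forces the ring oxygen cis to C8. Heating then triggers an Ireland–Claisen rearrangement of the allylic ester unit O–C6–C5=C10; the closest known reactions are the ring-contracting Claisen rearrangement of lactone silyl ketene acetals and the cuprate-initiated conjugate addition/Ireland–Claisen tandem. Ring B is closed by the suprafacial [3,3] shift itself, through the boat-like transition state that the lactone tether C7–C8 enforces: C9–C10 forms as C6–O breaks, the six-membered lactone contracts to the cyclohexene, and the alkene is transposed to C5=C6. C10 is controlled by the C6 carbinol centre (the new bond forms on the alkene face from which the oxygen departs, the ring A alkene geometry being fixed), and quaternary C9 by the fixed ketene acetal geometry in the boat, which places the carboxyl carbon (later C20) cis to the C8 methyl and trans to H10, and the side chain cis to H10. The step needs 1,4-addition to outrun SN2' attack of the cuprate on the allylic lactone and the sigmatropic shift to outrun ionisation of the C6–O bond; the first is secured by TMSCl activation at −78 °C, the second by the non-polar, amine-buffered medium and by ring A turning its pseudoaxial C4 substituent away from the OSiMe3 group.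

**Step 15**
Reactants: 23 acid
Product: 25 methyl (3R)-5-[(1S,2S,5R,8aR)-5-[(acetyloxy)methyl]-1-formyl-2,5-dimethyl-1,2,3,5,6,7,8,8a-octahydronaphthalen-1-yl]-3-methylpentanoate, via acid chloride 24 (not isolated)
Conditions: 1-chloro-N,N,2-trimethylprop-1-en-1-amine, CH2Cl2, 0 °C → rt; then LiAlH(OtBu)3, THF, −78 °C
Reagents that add atoms: none
Why: Neutral acid chloride formation (no HCl, so the γ,δ-alkene is not lactonised) followed by reduction with the bulky alkoxyaluminium hydride should stop at the aldehyde and spare acetate and methyl ester.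

**Step 16**
Reactants: 25 aldehyde
Product: 27 methyl (3R)-5-[(1R,2S,5R,8aS)-5-[(acetyloxy)methyl]-1,2,5-trimethyl-1,2,3,5,6,7,8,8a-octahydronaphthalen-1-yl]-3-methylpentanoate, via tosylhydrazone 26 (not isolated)
Conditions: TsNHNH2, EtOH, 60 °C; evaporate; catecholborane, CHCl3, 0 °C → rt; then NaOAc·3H2O, reflux
Reagents that add atoms: none
Why: Tosylhydrazone reduction with catecholborane (hydride addition to C=N, then acetate-induced loss of sulfinate and N2 from the diazene) should turn the neopentyl CHO into the C20 methyl under conditions that tolerate both esters; the C9 and C10 descriptors change by priority only.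

**Step 17**
Reactants: 27 methyl ester
Product: 28 (3R)-5-[(1R,2S,5R,8aS)-5-[(acetyloxy)methyl]-1,2,5-trimethyl-1,2,3,5,6,7,8,8a-octahydronaphthalen-1-yl]-3-methylpentanoic acid (CNP0148247.1)
Conditions: LiI, EtOAc, reflux; then 1 M HCl
Reagents that add atoms: none
Why: SN2 dealkylation of the methyl ester by iodide (nucleophilic ester cleavage) should unmask C15 only, because the alkyl carbon of the acetate (C18) is neopentyl and inert to this mode.

**Compound list**

1 | ethyl 2-oxocyclohexane-1-carboxylate | CCOC(=O)C1CCCCC1=O | starting material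
2 | tert-butyl L-valinate [tert-butyl (2S)-2-amino-3-methylbutanoate] | CC(C)[C@H](N)C(=O)OC(C)(C)C | starting material
3 | ethyl 2-{[(2S)-1-tert-butoxy-3-methyl-1-oxobutan-2-yl]amino}cyclohex-1-ene-1-carboxylate | CCOC(=O)C1=C(N[C@@H](C(C)C)C(=O)OC(C)(C)C)CCCC1 | intermediate
4 | ethyl (1R)-2-{[(2S)-1-tert-butoxy-3-methyl-1-oxobutan-2-yl]imino}-1-methylcyclohexane-1-carboxylate | CCOC(=O)[C@]1(C)CCCCC1=N[C@@H](C(C)C)C(=O)OC(C)(C)C | intermediate (not isolated)
5 | ethyl (1R)-1-methyl-2-oxocyclohexane-1-carboxylate | CCOC(=O)[C@]1(C)CCCCC1=O | intermediate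
6 | ethyl (1R)-1-methyl-2-{[(trifluoromethyl)sulfonyl]oxy}cyclohex-2-ene-1-carboxylate | CCOC(=O)[C@]1(C)CCCC=C1OS(=O)(=O)C(F)(F)F | intermediate
7 | (6S)-6-(hydroxymethyl)-6-methylcyclohex-1-en-1-yl trifluoromethanesulfonate | OC[C@]1(C)CCCC=C1OS(=O)(=O)C(F)(F)F | intermediate
8 | [(1S)-1-methyl-2-{[(trifluoromethyl)sulfonyl]oxy}cyclohex-2-en-1-yl]methyl acetate | CC(=O)OC[C@]1(C)CCCC=C1OS(=O)(=O)C(F)(F)F | intermediate
9 | [(1R)-2-formyl-1-methylcyclohex-2-en-1-yl]methyl acetate | CC(=O)OC[C@]1(C)CCCC=C1C=O | intermediate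
10 | O-[bis(isopinocampheyl)boryl] ether of 11 (Ipc groups of the (−)-α-pinene series) | CC(=O)OC[C@]1(C)CCCC=C1[C@@H](CC=C)OB([C@H]2C[C@H]3C[C@H](C3(C)C)[C@@H]2C)[C@H]2C[C@H]3C[C@H](C3(C)C)[C@@H]2C | intermediate (not isolated)
11 | [(1R)-2-[(1R)-1-hydroxybut-3-en-1-yl]-1-methylcyclohex-2-en-1-yl]methyl acetate | CC(=O)OC[C@]1(C)CCCC=C1[C@H](O)CC=C | intermediate
12 | (3R)-5-methoxy-3-methyl-5-oxopentanoic acid (methyl hydrogen (R)-3-methylglutarate) | OC(=O)C[C@@H](C)CC(=O)OC | starting material
13 | methyl (3R)-5-hydroxy-3-methylpentanoate | OCC[C@@H](C)CC(=O)OC | intermediate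
14 | methyl (3S)-5-iodo-3-methylpentanoate | ICC[C@@H](C)CC(=O)OC | intermediate
15 | tert-butyl 2-(diethoxyphosphoryl)acetate | CCOP(=O)(OCC)CC(=O)OC(C)(C)C | starting material
16 | 1-tert-butyl 7-methyl (5R)-2-(diethoxyphosphoryl)-5-methylheptanedioate (C2 epimers) | CCOP(=O)(OCC)C(CC[C@@H](C)CC(=O)OC)C(=O)OC(C)(C)C | intermediate (not isolated)
17 | 1-tert-butyl 7-methyl (5R)-5-methyl-2-methylideneheptanedioate | C=C(CC[C@@H](C)CC(=O)OC)C(=O)OC(C)(C)C | intermediate
18 | (5R)-7-methoxy-5-methyl-2-methylidene-7-oxoheptanoic acid | C=C(CC[C@@H](C)CC(=O)OC)C(=O)O | intermediate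
19 | 1-[(1R)-1-{(6R)-6-[(acetyloxy)methyl]-6-methylcyclohex-1-en-1-yl}but-3-en-1-yl] 7-methyl (5R)-5-methyl-2-methylideneheptanedioate | CC(=O)OC[C@]1(C)CCCC=C1[C@@H](CC=C)OC(=O)C(=C)CC[C@@H](C)CC(=O)OC | intermediate
20 | [(1R)-2-[(2R)-5-[(3R)-5-methoxy-3-methyl-5-oxopentyl]-6-oxo-3,6-dihydro-2H-pyran-2-yl]-1-methylcyclohex-2-en-1-yl]methyl acetate | CC(=O)OC[C@]1(C)CCCC=C1[C@H]2CC=C(CC[C@@H](C)CC(=O)OC)C(=O)O2 | intermediate
21 | [(1R)-2-[(2R,4S)-5-[(3R)-5-methoxy-3-methyl-5-oxopentyl]-4-methyl-6-[(trimethylsilyl)oxy]-3,4-dihydro-2H-pyran-2-yl]-1-methylcyclohex-2-en-1-yl]methyl acetate | CC(=O)OC[C@]1(C)CCCC=C1[C@H]2C[C@H](C)C(CC[C@@H](C)CC(=O)OC)=C(O[Si](C)(C)C)O2 | intermediate (not isolated)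
22 | trimethylsilyl (1S,2S,5R,8aR)-5-[(acetyloxy)methyl]-1-[(3R)-5-methoxy-3-methyl-5-oxopentyl]-2,5-dimethyl-1,2,3,5,6,7,8,8a-octahydronaphthalene-1-carboxylate | CC(=O)OC[C@]1(C)CCC[C@@H]2C1=CC[C@H](C)[C@@]2(C(=O)O[Si](C)(C)C)CC[C@@H](C)CC(=O)OC | intermediate (not isolated)
23 | (1S,2S,5R,8aR)-5-[(acetyloxy)methyl]-1-[(3R)-5-methoxy-3-methyl-5-oxopentyl]-2,5-dimethyl-1,2,3,5,6,7,8,8a-octahydronaphthalene-1-carboxylic acid | CC(=O)OC[C@]1(C)CCC[C@@H]2C1=CC[C@H](C)[C@@]2(C(=O)O)CC[C@@H](C)CC(=O)OC | intermediate
24 | (1S,2S,5R,8aR)-5-[(acetyloxy)methyl]-1-[(3R)-5-methoxy-3-methyl-5-oxopentyl]-2,5-dimethyl-1,2,3,5,6,7,8,8a-octahydronaphthalene-1-carbonyl chloride | CC(=O)OC[C@]1(C)CCC[C@@H]2C1=CC[C@H](C)[C@@]2(C(Cl)=O)CC[C@@H](C)CC(=O)OC | intermediate (not isolated)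
25 | methyl (3R)-5-[(1S,2S,5R,8aR)-5-[(acetyloxy)methyl]-1-formyl-2,5-dimethyl-1,2,3,5,6,7,8,8a-octahydronaphthalen-1-yl]-3-methylpentanoate | CC(=O)OC[C@]1(C)CCC[C@@H]2C1=CC[C@H](C)[C@@]2(C=O)CC[C@@H](C)CC(=O)OC | intermediate
26 | methyl (3R)-5-[(1S,2S,5R,8aR)-5-[(acetyloxy)methyl]-2,5-dimethyl-1-{[2-(4-methylbenzenesulfonyl)hydrazinylidene]methyl}-1,2,3,5,6,7,8,8a-octahydronaphthalen-1-yl]-3-methylpentanoate | CC(=O)OC[C@]1(C)CCC[C@@H]2C1=CC[C@H](C)[C@@]2(C=NNS(=O)(=O)c3ccc(C)cc3)CC[C@@H](C)CC(=O)OC | intermediate (not isolated)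
27 | methyl (3R)-5-[(1R,2S,5R,8aS)-5-[(acetyloxy)methyl]-1,2,5-trimethyl-1,2,3,5,6,7,8,8a-octahydronaphthalen-1-yl]-3-methylpentanoate | CC(=O)OC[C@]1(C)CCC[C@@H]2C1=CC[C@H](C)[C@@]2(C)CC[C@@H](C)CC(=O)OC | intermediate
28 | (3R)-5-[(1R,2S,5R,8aS)-5-[(acetyloxy)methyl]-1,2,5-trimethyl-1,2,3,5,6,7,8,8a-octahydronaphthalen-1-yl]-3-methylpentanoic acid | CC(=O)OC[C@]1(C)CCC[C@@H]2C1=CC[C@H](C)[C@@]2(C)CC[C@@H](C)CC(=O)O | target

**Step count.** Total: 17 steps. Longest linear sequence: 13 steps (steps 1–7 and 12–17); steps 8–11 make the side-chain acid 18.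

**Steps most likely to fail**

Step 14 (key step). The sigmatropic shift may stall because the boat transition state sets the OSiMe3 group against the substituents on C4, leaving the ketene acetal to ionise at the allylic C6–O bond or to desilylate; the 1,4-addition may also be incomplete on the trisubstituted enoate.

Step 6. Hydride transfer from tin to the vinylpalladium species may outrun CO insertion at the hindered enol triflate, giving simple reduction of the C–O bond instead of formylation. The fallback sets out from 8 and comes back at 9. Stille coupling with tributyl(hydroxymethyl)stannane (Pd(PPh3)4, LiCl, dioxane, 100 °C) would give the primary allylic alcohol F1, and MnO2 in CH2Cl2 at rt would oxidise it to enal 9.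

Step 16. Condensation at the neopentyl aldehyde may be slow, or the hydride addition and diazene fragmentation may be incomplete, leaving hydrazone or hydrazine. The fallback sets out from 25 and comes back at 27 by radical deoxygenation. NaBH4 in MeOH at 0 °C would give the neopentyl alcohol F2, O-phenyl chlorothionoformate with pyridine/DMAP would give the phenyl thionocarbonate F3, and Bu3SnH/AIBN in toluene at 110 °C (Barton–McCombie) should give 27; the primary C20 radical has no favourable cyclisation onto C5=C6.

Further compounds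
F1 | step 6 | [(1R)-2-(hydroxymethyl)-1-methylcyclohex-2-en-1-yl]methyl acetate | CC(=O)OC[C@]1(C)CCCC=C1CO
F2 | step 16 | methyl (3R)-5-[(1S,2S,5R,8aR)-5-[(acetyloxy)methyl]-1-(hydroxymethyl)-2,5-dimethyl-1,2,3,5,6,7,8,8a-octahydronaphthalen-1-yl]-3-methylpentanoate | CC(=O)OC[C@]1(C)CCC[C@@H]2C1=CC[C@H](C)[C@@]2(CO)CC[C@@H](C)CC(=O)OC
F3 | step 16 | methyl (3R)-5-[(1S,2S,5R,8aR)-5-[(acetyloxy)methyl]-2,5-dimethyl-1-{[(phenoxycarbonothioyl)oxy]methyl}-1,2,3,5,6,7,8,8a-octahydronaphthalen-1-yl]-3-methylpentanoate | CC(=O)OC[C@]1(C)CCC[C@@H]2C1=CC[C@H](C)[C@@]2(COC(=S)Oc3ccccc3)CC[C@@H](C)CC(=O)OC
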